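## Retrosynthetic overview
1. The O6 ester and the two free CH2OH groups come last: acylate a 15‑O‑silyl 6‑hydroxy‑germacranolide with silyl‑protected 4‑hydroxytiglic acid, then desilylate.
2. The ten‑membered ring comes from ring contraction of an 11‑membered cyclic alkenyl/alkyl boronate. C3 shifts 1,2 from B to C4, then B and I leave anti. This makes C3–C4 and fixes the C4=C5 geometry. The lactone C=O is parked as a silyl lactol during this step.
3. The open‑chain precursor comes from a zinc Barbier union (C6–C7) of a (5S)‑3‑(bromomethyl)butenolide with a (Z)‑β‑iodo enal. C8 controls C7 and C6.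
4. The butenolide derives from (R)‑vinyloxirane, acetylide, Me3Al, oxirane and 2‑(bromomethyl)acrylic acid. The enal derives from butynediol (Red‑Al/I2).
5. Ring order: butenolide (RCM), then the transient 11‑membered boracycle, then the ten‑membered carbocycle.

Assumption: germacrane numbering is used throughout (C1–C10 ring, C11–C13 acrylate unit, C14 = CH3 on C10, C15 = CH2O on C4); Bpin = 4,4,5,5‑tetramethyl‑1,3,2‑dioxaborolan‑2‑yl; 1 is bought enantiopure.

## Route

Step 1
Reactants: 1 (R)-2-vinyloxirane; 2 lithium acetylide–ethylenediamine complex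
Product: 3 (S)-hex-1-en-5-yn-3-ol
Conditions: DMSO, 0 °C → rt; then H2O
Reagents that add atoms: none
Why: SN2 epoxide opening by the hard acetylide at the unhindered CH2 terminus leaves the C–O stereocentre (future C8) untouched.

Step 2
Reactants: 3 (S)-hex-1-en-5-yn-3-ol; 4 oxirane
Product: 7 (3S,5E)-5-methylocta-1,5-diene-3,8-diol, via alkenylalane 5 (not isolated), via lithium alanate 6 (not isolated)
Conditions: Me3Al, Cp2ZrCl2 (20 mol %), CH2Cl2, 0 °C → rt; volatiles off; n-BuLi, THF–hexane, −78 → 0 °C; 4, −30 °C → rt; H2O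
Reagents that add atoms: trimethylaluminium C[Al](C)C
Why: Negishi Zr-catalysed syn-carboalumination puts CH3 on the internal alkyne carbon and fixes the E geometry of C1=C10, and the derived alanate opens oxirane with retention (alkenylalanate–epoxide alkylation).

Step 3
Reactants: 7 (3S,5E)-5-methylocta-1,5-diene-3,8-diol
Product: 8 (3S,5E)-8-iodo-5-methylocta-1,5-dien-3-ol
Conditions: I2 (1.05 equiv), PPh3, imidazole, CH2Cl2, −10 °C
Reagents that add atoms: iodine II
Why: Appel-type (Garegg–Samuelsson) iodination is much faster at the primary than at the secondary allylic hydroxyl.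

Step 4
Reactants: 8 (3S,5E)-8-iodo-5-methylocta-1,5-dien-3-ol
Product: 9 (3S,5E)-5-methyl-8-(Bpin)octa-1,5-dien-3-ol
Conditions: B2pin2, CuI (10 mol %), PPh3 (13 mol %), LiOMe, DMF, rt
Reagents that add atoms: bis(pinacolato)diboron CC1(C)OB(OC1(C)C)B1OC(C)(C)C(C)(C)O1
Why: Copper-catalysed borylation of a primary alkyl iodide tolerates the free alcohol and both alkenes.

Step 5
Reactants: 9 (3S,5E)-5-methyl-8-(Bpin)octa-1,5-dien-3-ol; 10 2-(bromomethyl)acrylic acid
Product: 11 (3S,5E)-5-methyl-8-(Bpin)octa-1,5-dien-3-yl 2-(bromomethyl)acrylate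
Conditions: DCC, DMAP (5 mol %), CH2Cl2, 0 °C
Reagents that add atoms: none
Why: Steglich esterification acylates O8 with retention, and the low DMAP loading spares the allylic bromide.

Step 6
Reactants: 11 (3S,5E)-5-methyl-8-(Bpin)octa-1,5-dien-3-yl 2-(bromomethyl)acrylate
Product: 12 (5S)-3-(bromomethyl)-5-[(2E)-2-methyl-5-(Bpin)pent-2-en-1-yl]furan-2(5H)-one
Conditions: Hoveyda–Grubbs II (5 mol %), toluene (5 mM), 80 °C
Reagents that add atoms: none
Why: Ring-closing metathesis joins only the two terminal methylene alkenes (C7=C11), while the trisubstituted alkene is inert.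

Step 7
Reactants: 13 but-2-yne-1,4-diol
Product: 14 4-(tert-butyldiphenylsilyloxy)but-2-yn-1-ol
Conditions: NaH (1.0 equiv), TBDPSCl (1.0 equiv), THF, 0 °C → rt
Reagents that add atoms: tert-butyldiphenylsilyl chloride CC(C)(C)[Si](Cl)(c1ccccc1)c1ccccc1
Why: Monosilylation through the sparingly soluble monosodium alkoxide differentiates the two ends (O15 protected, O6 free).

Step 8
Reactants: 14 4-(tert-butyldiphenylsilyloxy)but-2-yn-1-ol
Product: 16 (Z)-4-(tert-butyldiphenylsilyloxy)-3-iodobut-2-en-1-ol, via cyclic alanate 15 (not isolated)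
Conditions: Red-Al, Et2O, 0 °C; then I2, THF, −78 °C
Reagents that add atoms: iodine II
Why: Hydroxyl-directed trans-hydroalumination gives the five-membered alanate (H on C5, Al on C4 cis to C6), and iodinolysis with retention gives the iodide with I cis to C6.

Step 9
Reactants: 16 (Z)-4-(tert-butyldiphenylsilyloxy)-3-iodobut-2-en-1-ol
Product: 17 (Z)-4-(tert-butyldiphenylsilyloxy)-3-iodobut-2-enal
Conditions: MnO2 (15 equiv), CH2Cl2, rt
Reagents that add atoms: none
Why: Neutral MnO2 allylic oxidation stops at the enal and does not isomerise the trisubstituted iodoalkene.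

Step 10
Reactants: 12 (5S)-3-(bromomethyl)-5-[(2E)-2-methyl-5-(Bpin)pent-2-en-1-yl]furan-2(5H)-one; 17 (Z)-4-(tert-butyldiphenylsilyloxy)-3-iodobut-2-enal
Product: 19 (6S,7S,8S)-seco-alcohol, a 4,5-trans α-methylene-γ-butyrolactone carrying the C6 carbinol, via allylzinc bromide 18 (not isolated)
Conditions: Zn dust, THF–sat. aq NH4Cl, 0 °C → rt
Reagents that add atoms: none
Why: In this Barbier SE2′ allylation the ring-locked E-type allylzinc attacks through C7 on the face anti to the C8 side chain (7,8-trans) via a chair transition state (6,7-anti), which regenerates the exocyclic methylene.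

Step 11
Reactants: 19 (6S,7S,8S)-seco-alcohol
Product: 20 6-O-TBS ether of 19 (6S,7R,8S; same spatial arrangement)
Conditions: TBSOTf, 2,6-lutidine, CH2Cl2, −78 → 0 °C
Reagents that add atoms: tert-butyldimethylsilyl triflate CC(C)(C)[Si](C)(C)OS(=O)(=O)C(F)(F)F
Why: Silyl ether formation blocks O6 so that C12 can only stay bound to O8 at the lactol stage, and TBS resists O→C silyl shift in step 13.

Step 12
Reactants: 20 6-O-TBS ether of 19
Product: 22 12-O-TES lactol ether of 20 (C12 epimers), via aluminium lactolate 21 (not isolated)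
Conditions: DIBAL-H (1.2 equiv), CH2Cl2, −78 °C; then pyridine, TESOTf, −78 → −20 °C
Reagents that add atoms: triethylsilyl triflate CC[Si](CC)(CC)OS(=O)(=O)C(F)(F)F
Why: Reductive silylation (1,2-reduction of the lactone and trapping of the stable aluminium hemiacetal) removes the only carbonyl group before organolithium chemistry.

Step 13
Reactants: 22 12-O-TES lactol ether of 20
Product: 26 (1(10)E,4Z,6R,7R,8S)-6-(TBSO)-15-(TBDPSO)-12-(TESO)-8,12-epoxygermacra-1(10),4,11(13)-triene (C12 epimers), via alkenyllithium 23 (not isolated), via cyclic boronate 24 (not isolated), via iodoboronate 25 (not isolated)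
Conditions: t-BuLi (2.05 equiv), Et2O–pentane (2 mM), −78 °C, 20 min; I2, THF, −78 °C; NaOMe, MeOH, −78 °C → rt
Reagents that add atoms: none
Why: Proposed new method: ring-contractive macrocyclic Zweifel olefination, in which I/Li exchange with retention gives 23, its C4 carbanion (cis to C6) is captured by the tethered primary Bpin to give the 11-membered boronate 24 whose alkene is cis within the ring and so little strained, I2 forms the iodonium ion of this electron-rich alkenylboronate, C3 migrates from B to C4 anti to the C–I bond (1,2-metalate shift, ring 11 → 10, with C4–C5 still sp3 so the strain of the second E-olefin is not yet paid), and methoxide-triggered anti elimination of B and I from 25 gives stereospecifically the alkene with C3 trans to C6 from either iodonium face; halogen–lithium exchange should outrun attack of t-BuLi on boron as in in-situ-quench borylations, Et2O and the TBS group suppress the 1,4-silyl shift, and the closest known reaction type is the intermolecular Zweifel olefination of alkenyllithium/boronic ester ate complexes, which has not been used to close or contract a medium ring.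

Step 14
Reactants: 26 macrocyclic 12-O-TES lactol ether
Product: 28 (1(10)E,4Z,6R,7R,8S)-6-(TBSO)-15-(TBDPSO)germacra-1(10),4,11(13)-trien-12,8-olide, via lactol 27 (not isolated)
Conditions: IBX (3 equiv), wet DMSO, rt
Reagents that add atoms: none
Why: IBX oxidative desilylation cleaves the labile anomeric TES ether and oxidises the lactol to the lactone, leaves TBS and TBDPS in place, and cannot move C12 to O6 because O6 is blocked.

Step 15
Reactants: 28 6-O-TBS, 15-O-TBDPS germacranolide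
Product: 29 (1(10)E,4Z,6R,7S,8S)-6-hydroxy-15-(TBDPSO)germacra-1(10),4,11(13)-trien-12,8-olide (same spatial arrangement; the C7 descriptor changes by CIP priority only)
Conditions: HF·pyridine, excess pyridine, THF, 0 °C → rt, monitored
Reagents that add atoms: none
Why: Buffered fluoride desilylation removes TBS much faster than TBDPS and is mild enough for the acid-sensitive 1,5-diene.

Step 16
Reactants: 30 allyl alcohol
Product: 31 allyl tert-butyldimethylsilyl ether
Conditions: TBSCl, imidazole, CH2Cl2, rt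
Reagents that add atoms: tert-butyldimethylsilyl chloride CC(C)(C)[Si](C)(C)Cl
Why: This is a standard silyl protection of a primary alcohol.

Step 17
Reactants: 31 allyl tert-butyldimethylsilyl ether; 32 methacrolein
Product: 33 (E)-4-(tert-butyldimethylsilyloxy)-2-methylbut-2-enal
Conditions: Hoveyda–Grubbs II (2.5 mol %), 32 (3 equiv), CH2Cl2, 40 °C
Reagents that add atoms: none
Why: Olefin cross metathesis of a terminal alkene with methacrolein gives the trisubstituted enal with high E selectivity (side-chain geometry set).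

Step 18
Reactants: 33 (E)-4-(tert-butyldimethylsilyloxy)-2-methylbut-2-enal
Product: 34 (E)-4-(tert-butyldimethylsilyloxy)-2-methylbut-2-enoic acid
Conditions: NaClO2, NaH2PO4, 2-methyl-2-butene, t-BuOH–H2O, rt
Reagents that add atoms: sodium chlorite [Na+].[O-]Cl=O
Why: Pinnick oxidation converts the enal into the acid without touching the alkene geometry or the silyl ether.

Step 19
Reactants: 29 6-hydroxy-15-(TBDPSO) germacranolide; 34 (E)-4-(tert-butyldimethylsilyloxy)-2-methylbut-2-enoic acid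
Product: 35 bis-silyl ether of the target (6R,7R,8S)
Conditions: DCC, DMAP, CH2Cl2, 0 °C → rt
Reagents that add atoms: none
Why: Steglich esterification acylates the only free hydroxyl (O6) with retention.

Step 20
Reactants: 35 bis-silyl ether of the target
Product: 36 (1(10)E,4Z,6R,7R,8S)-15-hydroxy-6-[(E)-4-hydroxy-2-methylbut-2-enoyloxy]germacra-1(10),4,11(13)-trien-12,8-olide (target)
Conditions: HF·pyridine (excess), pyridine, THF, rt, 24 h
Reagents that add atoms: none
Why: Global fluoride desilylation frees both primary allylic alcohols under buffered conditions that spare the α-methylene lactone, the ester and the diene.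

## Compound list
1 | (R)-2-vinyloxirane | C=C[C@@H]1CO1 | starting material
2 | lithium acetylide–ethylenediamine complex | [Li]C#C.NCCN | starting material
3 | (S)-hex-1-en-5-yn-3-ol | O[C@H](C=C)CC#C | intermediate
4 | oxirane | C1CO1 | starting material
5 | (E)-alkenyldimethylalane, O8 as dimethylaluminium alkoxide | C[Al](C)O[C@H](C=C)C/C(C)=C/[Al](C)C | intermediate (not isolated)
6 | lithium n-butyl(alkenyl)dimethylalanate | C[Al](C)O[C@H](C=C)C/C(C)=C/[Al-](C)(C)CCCC.[Li+] | intermediate (not isolated)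
7 | (3S,5E)-5-methylocta-1,5-diene-3,8-diol | O[C@H](C=C)C/C(C)=C/CCO | intermediate
8 | (3S,5E)-8-iodo-5-methylocta-1,5-dien-3-ol | O[C@H](C=C)C/C(C)=C/CCI | intermediate
9 | (3S,5E)-5-methyl-8-(Bpin)octa-1,5-dien-3-ol | O[C@H](C=C)C/C(C)=C/CCB1OC(C)(C)C(C)(C)O1 | intermediate
10 | 2-(bromomethyl)acrylic acid | C=C(CBr)C(=O)O | starting material
11 | (3S,5E)-5-methyl-8-(Bpin)octa-1,5-dien-3-yl 2-(bromomethyl)acrylate | C=C(CBr)C(=O)O[C@H](C=C)C/C(C)=C/CCB1OC(C)(C)C(C)(C)O1 | intermediate
12 | (5S)-3-(bromomethyl)-5-[(2E)-2-methyl-5-(Bpin)pent-2-en-1-yl]furan-2(5H)-one | O=C1O[C@H](C=C1CBr)C/C(C)=C/CCB2OC(C)(C)C(C)(C)O2 | intermediate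
13 | but-2-yne-1,4-diol | OCC#CCO | starting material
14 | 4-(tert-butyldiphenylsilyloxy)but-2-yn-1-ol | OCC#CCO[Si](c1ccccc1)(c1ccccc1)C(C)(C)C | intermediate
15 | sodium 1,2-oxaaluminacyclopent-3-ene alanate (Al on C4, cis to C6) | COCCO[Al-]1(OCCOC)OCC=C1CO[Si](c2ccccc2)(c2ccccc2)C(C)(C)C.[Na+] | intermediate (not isolated)
16 | (Z)-4-(tert-butyldiphenylsilyloxy)-3-iodobut-2-en-1-ol | OC/C=C(\I)CO[Si](c1ccccc1)(c1ccccc1)C(C)(C)C | intermediate
17 | (Z)-4-(tert-butyldiphenylsilyloxy)-3-iodobut-2-enal | O=C/C=C(\I)CO[Si](c1ccccc1)(c1ccccc1)C(C)(C)C | intermediate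
18 | allylzinc bromide from 12 | O=C1O[C@H](C=C1C[Zn]Br)C/C(C)=C/CCB2OC(C)(C)C(C)(C)O2 | intermediate (not isolated)
19 | (4S,5S)-4-[(1S,2Z)-4-(TBDPSO)-1-hydroxy-3-iodobut-2-en-1-yl]-3-methylidene-5-[(2E)-2-methyl-5-(Bpin)pent-2-en-1-yl]oxolan-2-one (4,5-trans, C6/C7 anti) | C=C1C(=O)O[C@@H](C/C(C)=C/CCB2OC(C)(C)C(C)(C)O2)[C@@H]1[C@H](O)/C=C(\I)CO[Si](c3ccccc3)(c3ccccc3)C(C)(C)C | intermediate
20 | 6-O-TBS ether of 19 | C=C1C(=O)O[C@@H](C/C(C)=C/CCB2OC(C)(C)C(C)(C)O2)[C@@H]1[C@H](O[Si](C)(C)C(C)(C)C)/C=C(\I)CO[Si](c3ccccc3)(c3ccccc3)C(C)(C)C | intermediate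
21 | diisobutylaluminium lactolate of 20 (C12 epimers) | C=C1C(O[Al](CC(C)C)CC(C)C)O[C@@H](C/C(C)=C/CCB2OC(C)(C)C(C)(C)O2)[C@@H]1[C@H](O[Si](C)(C)C(C)(C)C)/C=C(\I)CO[Si](c3ccccc3)(c3ccccc3)C(C)(C)C | intermediate (not isolated)
22 | 12-O-TES lactol ether of 20 (C12 epimers) | C=C1C(O[Si](CC)(CC)CC)O[C@@H](C/C(C)=C/CCB2OC(C)(C)C(C)(C)O2)[C@@H]1[C@H](O[Si](C)(C)C(C)(C)C)/C=C(\I)CO[Si](c3ccccc3)(c3ccccc3)C(C)(C)C | intermediate
23 | C4 alkenyllithium from 22 (Li cis to C6) | C=C1C(O[Si](CC)(CC)CC)O[C@@H](C/C(C)=C/CCB2OC(C)(C)C(C)(C)O2)[C@@H]1[C@H](O[Si](C)(C)C(C)(C)C)/C=C(\[Li])CO[Si](c3ccccc3)(c3ccccc3)C(C)(C)C | intermediate (not isolated)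
24 | lithium 11-membered cyclic alkenyl(alkyl) pinacol boronate (B between C3 and C4, B cis to C6) | C=C1C(O[Si](CC)(CC)CC)O[C@H]2C/C(C)=C/CC[B-]3(OC(C)(C)C(C)(C)O3)/C(CO[Si](c4ccccc4)(c4ccccc4)C(C)(C)C)=C\[C@@H](O[Si](C)(C)C(C)(C)C)[C@H]12.[Li+] | intermediate (not isolated)
25 | ten-membered 4-Bpin-5-iodo compound (C3 and I added anti; one of two facial isomers drawn, both give 26) | C=C1C(O[Si](CC)(CC)CC)O[C@H]2C/C(C)=C/CC[C@@](B3OC(C)(C)C(C)(C)O3)(CO[Si](c4ccccc4)(c4ccccc4)C(C)(C)C)[C@H](I)[C@@H](O[Si](C)(C)C(C)(C)C)[C@H]12 | intermediate (not isolated)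
26 | (1(10)E,4Z,6R,7R,8S)-6-(TBSO)-15-(TBDPSO)-12-(TESO)-8,12-epoxygermacra-1(10),4,11(13)-triene (C12 epimers) | C=C1C(O[Si](CC)(CC)CC)O[C@H]2C/C(C)=C/CC/C(CO[Si](c3ccccc3)(c3ccccc3)C(C)(C)C)=C/[C@@H](O[Si](C)(C)C(C)(C)C)[C@H]12 | intermediate
27 | corresponding free 12-lactol (C12 epimers) | C=C1C(O)O[C@H]2C/C(C)=C/CC/C(CO[Si](c3ccccc3)(c3ccccc3)C(C)(C)C)=C/[C@@H](O[Si](C)(C)C(C)(C)C)[C@H]12 | intermediate (not isolated)
28 | (1(10)E,4Z,6R,7R,8S)-6-(TBSO)-15-(TBDPSO)germacra-1(10),4,11(13)-trien-12,8-olide | C=C1C(=O)O[C@H]2C/C(C)=C/CC/C(CO[Si](c3ccccc3)(c3ccccc3)C(C)(C)C)=C/[C@@H](O[Si](C)(C)C(C)(C)C)[C@H]12 | intermediate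
29 | (1(10)E,4Z,6R,7S,8S)-6-hydroxy-15-(TBDPSO)germacra-1(10),4,11(13)-trien-12,8-olide | C=C1C(=O)O[C@H]2C/C(C)=C/CC/C(CO[Si](c3ccccc3)(c3ccccc3)C(C)(C)C)=C/[C@@H](O)[C@H]12 | intermediate
30 | allyl alcohol | C=CCO | starting material
31 | allyl tert-butyldimethylsilyl ether | C=CCO[Si](C)(C)C(C)(C)C | intermediate
32 | methacrolein | C=C(C)C=O | starting material
33 | (E)-4-(tert-butyldimethylsilyloxy)-2-methylbut-2-enal | O=C/C(C)=C/CO[Si](C)(C)C(C)(C)C | intermediate
34 | (E)-4-(tert-butyldimethylsilyloxy)-2-methylbut-2-enoic acid | OC(=O)/C(C)=C/CO[Si](C)(C)C(C)(C)C | intermediate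
35 | 15-O-TBDPS, 4'-O-TBS ether of the target | C=C1C(=O)O[C@H]2C/C(C)=C/CC/C(CO[Si](c3ccccc3)(c3ccccc3)C(C)(C)C)=C/[C@@H](OC(=O)/C(C)=C/CO[Si](C)(C)C(C)(C)C)[C@H]12 | intermediate
36 | (1(10)E,4Z,6R,7R,8S)-15-hydroxy-6-[(E)-4-hydroxy-2-methylbut-2-enoyloxy]germacra-1(10),4,11(13)-trien-12,8-olide | C=C1C(=O)O[C@H]2C/C(C)=C/CC/C(CO)=C/[C@@H](OC(=O)/C(C)=C/CO)[C@H]12 | target

## Step count and risks
Total steps: 20. Longest linear sequence: 14 (steps 1–6, 10–15, 19, 20).

**Step 13 (new ring contraction).**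
- Risks: t-BuLi may attack the Bpin before exchange. Boronate formation may be oligomeric instead of 11-membered. The TBS group may shift 1,4. The anti elimination to the strained E-olefin may be slow.
- The fallback sets out from 9 and 16 and uses known chemistry only.
- Compound 9 is silylated (TBSCl, imidazole) to the silyl ether F1. Compound 16 is silylated likewise to the bis-silyl ether F2.
- F2 is lithiated (t-BuLi, Et2O, −78 °C) and treated with F1, then with I2 and NaOMe. This ordinary intermolecular Zweifel olefination gives the open-chain triene F3 with the same C4=C5 geometry.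
- HF·pyridine removes both TBS groups to give the diol F4.
- TEMPO/PhI(OAc)2 oxidises only the primary allylic alcohol to the hydroxy enal F5.
- DCC coupling with 10 gives the ester F6, and ring-closing metathesis gives the bromomethylbutenolide enal F7.
- CrCl2 in THF at high dilution closes C6–C7 by an intramolecular Nozaki–Hiyama (Barbier-type) allylation, a ring closure already used for germacranolides. The fallback comes back to the route at 29.

**Step 10 (C6/C7 diastereoselectivity of the Barbier union).**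
- The fallback sets out from 12 and 17.
- If the union gives mainly the 6-epimeric alcohol F8, this is isolated and inverted by a Mitsunobu reaction (chloroacetic acid, DIAD, PPh3). SN2′ attack is blocked by the fully substituted C4. The product is the chloroacetate F9.
- Neutral cleavage with thiourea/NaHCO3 in EtOH then comes back to the route at 19.

**Step 15 (hindered secondary TBS versus primary TBDPS).**
- The fallback sets out from 28.
- Both silyl groups are removed with TBAF/AcOH to give the 6,15-diol F10.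
- Only the primary allylic hydroxyl is then re-silylated (TBDPSCl, imidazole, CH2Cl2, −20 °C). This comes back to the route at 29.

Further compounds
F1 | step 13 | (3S,5E)-3-(TBSO)-5-methyl-8-(Bpin)octa-1,5-diene | CC(C)(C)[Si](C)(C)O[C@H](C=C)C/C(C)=C/CCB1OC(C)(C)C(C)(C)O1
F2 | step 13 | (Z)-1-(TBSO)-4-(TBDPSO)-3-iodobut-2-ene | CC(C)(C)[Si](C)(C)OC/C=C(\I)CO[Si](c1ccccc1)(c1ccccc1)C(C)(C)C
F3 | step 13 | open-chain (1(10)E,4Z,8S)-triene, 6-O-TBS, 8-O-TBS, 15-O-TBDPS | CC(C)(C)[Si](C)(C)O[C@H](C=C)C/C(C)=C/CC/C(CO[Si](c1ccccc1)(c1ccccc1)C(C)(C)C)=C/CO[Si](C)(C)C(C)(C)C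
F4 | step 13 | corresponding 6,8-diol | O[C@H](C=C)C/C(C)=C/CC/C(CO[Si](c1ccccc1)(c1ccccc1)C(C)(C)C)=C/CO
F5 | step 13 | corresponding 8-hydroxy C6 enal | O[C@H](C=C)C/C(C)=C/CC/C(CO[Si](c1ccccc1)(c1ccccc1)C(C)(C)C)=C/C=O
F6 | step 13 | 8-O-[2-(bromomethyl)acryloyl] ester of F5 | C=C(CBr)C(=O)O[C@H](C=C)C/C(C)=C/CC/C(CO[Si](c1ccccc1)(c1ccccc1)C(C)(C)C)=C/C=O
F7 | step 13 | (5S)-3-(bromomethyl)butenolide carrying the C6 enal chain | O=C1O[C@H](C=C1CBr)C/C(C)=C/CC/C(CO[Si](c2ccccc2)(c2ccccc2)C(C)(C)C)=C/C=O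
F8 | step 10 | 6-epimer of 19 | C=C1C(=O)O[C@@H](C/C(C)=C/CCB2OC(C)(C)C(C)(C)O2)[C@@H]1[C@@H](O)/C=C(\I)CO[Si](c3ccccc3)(c3ccccc3)C(C)(C)C
F9 | step 10 | 6-O-chloroacetate of 19 | C=C1C(=O)O[C@@H](C/C(C)=C/CCB2OC(C)(C)C(C)(C)O2)[C@@H]1[C@H](OC(=O)CCl)/C=C(\I)CO[Si](c3ccccc3)(c3ccccc3)C(C)(C)C
F10 | step 15 | (1(10)E,4Z)-6,15-dihydroxygermacra-1(10),4,11(13)-trien-12,8-olide, configured as 29 | C=C1C(=O)O[C@H]2C/C(C)=C/CC/C(CO)=C/[C@@H](O)[C@H]12
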